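Z goes slowly in both earlier runs, over minutes, and the reckoning here reduces each run to one averaged time.

common to all: Z 12 mM
- ochre: L 20 mM; run made earlier
- amber: L 42 mM; run made earlier
- theta: L 18.0 mM; time 15 min
- epsilon: L 36.0 mM; time 15 min

| run | time / min | Q / % | D / % | Z / % |
|---|---|---|---|---|
| ochre | 0.667 | 2.1 | 3.7 | 94.2 |
| ochre | 1.00 | 3.2 | 5.3 | 91.7 |
| ochre | 1.33 | 4.8 | 7.3 | 91.0 |
| ochre | 2.00 | 4.2 | 10.7 | 88.0 |
| ochre | 3.00 | 7.0 | 14.1 | 79.3 |
| ochre | 5.00 | 10.7 | 20.3 | 70.5 |
| ochre | 8.00 | 12.6 | 28.0 | 61.3 |
| amber | 1.00 | 10.3 | 8.3 | 80.9 |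
| amber | 2.00 | 18.2 | 18.6 | 65.3 |
| amber | 3.00 | 21.8 | 23.1 | 54.0 |
| amber | 4.00 | 25.8 | 28.0 | 47.8 |
| amber | 5.00 | 28.7 | 30.2 | 38.5 |
| amber | 6.00 | 32.9 | 34.9 | 33.6 |
| amber | 8.00 | 37.4 | 40.3 | 24.5 |

(scatter of a reading: 1 percentage point)

* which of these there is most of at the end, counted by the Z in it, theta (Z / D / Q)
* which of these there is most of at the end, counted by the Z in it, epsilon (Z / D / Q)
* amount of the one of these that there is most of at the end, in percent of the Z charged, theta
* amount of the one of these that there is most of at the end, in percent of the Z charged, epsilon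

The tables are read at their last rows, 8.00 min in ochre and 8.00 min in amber. The ratio Q/D stands at 0.450 in ochre and 0.928 in amber, higher with more L charged. The reckoning here therefore assumes, with L unread, that D takes one L and Q takes two. Each Z consumed then draws 1.31 L in ochre and 1.48 in amber.

The working L, written L̄, is the charge less half of what has been drawn: 16.8 mM in ochre and 35.1 mM in amber. Dividing L̄ by Q/D gives L*, the L at which both products form equally fast: 37.4 mM in ochre and 37.8 mM in amber, so 37.6 mM is taken. The selectivity Q/D is then L̄/L*, a ratio that changes with L.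

Z then goes at a rate proportional to L̄(1 + L̄/L*). Dividing the elapsed time by the natural logarithm of Z charged over Z left gives 16.3 min in ochre and 5.69 min in amber. This τ̄, the working time of Z, scales inversely with that rate.

Theta is tried with half of its Z consumed, at ochre's draw, so L̄ is 14.1 mM and τ̄ is 20.6 min. Z ends at 48.3 %, which bears out the trial, and D at 37.6 %, so Z leads.

Epsilon is tried with its whole Z consumed, at amber's draw, so L̄ is 27.1 mM and τ̄ is 8.25 min. Z ends at 16.2 %, D at 48.7 % and Q at 35.1 %, so D leads.

The forecast names Z at 49 % for theta, higher than the reckoning here, and D at 49 % for epsilon, on the ground that “Z falls faster than first order in L”.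

    Z + L → D (k = 2.80 M⁻¹ min⁻¹)
    Z + 2 L → Q (k = 71.0 M⁻² min⁻¹)

Theta ends with Z at 47.9 %, and epsilon with D at 48.7 %. At the end of theta, 56.2 % of the charged L is still free. The Z of theta corresponds to a working time of 20.4 min, beside the 20.6 min reckoned. In the neighbour flask with 20 mM of Z, and theta's L and time, the same trial gives L̄ of 11.4 mM and τ̄ of 26.7 min, hence Z at 57.0 %; that flask ends with Z at 55.5 %.

(The earlier runs and the new flask come from a simulation on assumed constants; the scatter is artificial.)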